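**Plan**
Retrosynthesis: the two ester C–O bonds (C10 angelate, C6 4-hydroxybenzoate) are cut first; the C8 methyl and C8=C9 go back through a C10 enone to a saturated C10 carbinol; C6–O/C5–H go back to a C5=C6 alkene and C4–isopropyl to a C4 ketone; then C1–C2 is cut (Nazarov) and the C4–C5 acyl bond (carbonylative coupling), leaving a 3-iodo-2-methylcycloheptenol derived from cycloheptane-1,3-dione.
Forward: the seven-membered ring is bought; the five-membered ring is closed onto it in one step by 4π electrocyclisation of a cycloheptenyl vinyl ketone; C4, then C5/C6, then C8/C10 are elaborated, and the angelate goes on last.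
Stereochemistry: a CBS reduction sets C10; conrotation anti to the C10 silyloxy group passes this on to quaternary C1; the C1 methyl then directs isopropyl addition (C4), hydroboration (C5, C6) and the Luche reduction that restores C10 after it has served as the enone carbonyl for introducing the C8 methyl.

Key step: step 6

Remark: locants C1–C10 refer to the bicyclic core (C1 = methyl-bearing ring-fusion carbon, C2/C3 = cyclopentane CH2, C4 = carbinol carbon, C5 = ring-fusion CH, C6–C10 = rest of the seven-membered ring, with C6 aroyloxy, C8 methyl, C10 angeloyloxy). β is the face of the C1 methyl, α the opposite face. 4-(Triisopropylsilyloxy)benzoic acid is assumed not to be purchasable and is made in step 9.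

**Step 1**
Reactants: 1 cycloheptane-1,3-dione
Product: 2 2-methylcycloheptane-1,3-dione
Conditions: MeI (1.05 equiv), K2CO3, acetone, 50 °C
Reagents that add atoms: iodomethane, CI
Why: C-alkylation of the stabilised β-diketone enolate with a soft electrophile (classical 2-alkylation of cyclic 1,3-diones), with near-stoichiometric MeI to limit the 2,2-dimethyl by-product.

**Step 2**
Reactants: 2 2-methylcycloheptane-1,3-dione
Product: 3 3-iodo-2-methylcyclohept-2-en-1-one
Conditions: PPh3, I2, MeCN, rt; then Et3N, 80 °C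
Reagents that add atoms: iodine, II
Why: Ph3PI2 turns the enol oxygen into an oxyphosphonium leaving group that iodide displaces by addition–elimination (β-iodo enone synthesis from cyclic 1,3-diones), and the symmetry of 2 allows only one product.

**Step 3**
Reactants: 3 3-iodo-2-methylcyclohept-2-en-1-one
Product: 4 (S)-3-iodo-2-methylcyclohept-2-en-1-ol
Conditions: (R)-2-methyl-CBS-oxazaborolidine (20 mol %), BH3·SMe2, THF, −20 °C
Reagents that add atoms: none
Why: Corey–Bakshi–Shibata reduction in which the fully substituted alkenyl arm is the large group and the ring CH2 the small one, so the (R)-catalyst should deliver hydride to the face that gives the (S)-carbinol (future C10), as is usual for 2-substituted cycloalkenones.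

**Step 4**
Reactants: 4 (S)-3-iodo-2-methylcyclohept-2-en-1-ol
Product: 5 (S)-tert-butyl[(3-iodo-2-methylcyclohept-2-en-1-yl)oxy]dimethylsilane
Conditions: TBSCl, imidazole, DMF, rt
Reagents that add atoms: tert-butyldimethylsilyl chloride, CC(C)(C)[Si](C)(C)Cl
Why: standard silylation of a secondary allylic alcohol, which leaves the stereocentre untouched and installs the bulky group that later directs the electrocyclisation.

**Step 5**
Reactants: 5 (S)-tert-butyl[(3-iodo-2-methylcyclohept-2-en-1-yl)oxy]dimethylsilane, 6 tributyl(vinyl)stannane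
Product: 7 (S)-1-[3-(tert-butyldimethylsilyloxy)-2-methylcyclohept-1-en-1-yl]prop-2-en-1-one
Conditions: Pd(PPh3)4 (5 mol %), CO (3 atm), THF, 55 °C
Reagents that add atoms: carbon monoxide, [C-]#[O+]
Why: carbonylative Stille coupling (oxidative addition of zerovalent palladium to the vinyl iodide, CO insertion favoured by the hindered alkenylpalladium and CO pressure, transmetalation from tin, reductive elimination) gives the cross-conjugated dienone, the standard entry to Nazarov substrates.

**Step 6**
Reactants: 7 (S)-1-[3-(tert-butyldimethylsilyloxy)-2-methylcyclohept-1-en-1-yl]prop-2-en-1-one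
Product: 8 (3aS,4S)-4-(tert-butyldimethylsilyloxy)-3a-methyl-3,3a,4,5,6,7-hexahydroazulen-1(2H)-one (C4 ketone, C5=C6 alkene, 1β-methyl, 10β-silyloxy)
Conditions: BF3·OEt2 (2 equiv), CH2Cl2, −20 to 10 °C; NaHCO3 quench
Reagents that add atoms: none
Why: BF3 coordination to the ketone of 7 gives the oxidopentadienyl cation C1=C5–C4–C3=C2, whose thermally allowed 4π conrotatory electrocyclisation forms the C1–C2 bond and an oxyallyl cation (C3–C4–C5); loss of H+ from C6 and protonation of the dienolate at C3 then give enone 8. The closest known reaction type is the Lewis acid Nazarov cyclisation of 2-alkyl-1-acylcycloalkenes, which builds ring-fusion quaternary carbons. The cyclopentane ring (C1–C2–C3–C4–C5) is closed by this electrocyclic bond formation between the two termini of the pentadienyl cation, annulated onto the existing seven-membered ring. The one new stereocentre, C1, is controlled by C10: A(1,2) strain with the C1 methyl holds the silyloxy group pseudoaxial, so the conrotation that brings C2 onto the opposite face is favoured and CH3 ends cis to the C10 oxygen. The step needs torquoselectivity, supplied by that bulky allylic substituent next to the rotating terminus, and regioselective termination, supplied by the substrate because C1 has no hydrogen and the tertiary terminus C5 of the oxyallyl cation loses the adjacent C6 proton to give the more substituted conjugated C5=C6 alkene instead of the C2=C3 isomer. The unsubstituted vinyl terminus keeps the fully substituted C1 accessible, and the low temperature is meant to hold back 1,2-shifts from C1 into the oxyallyl cation and loss of the silyl ether.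

**Step 7**
Reactants: 8 (3aS,4S)-4-(tert-butyldimethylsilyloxy)-3a-methyl-3,3a,4,5,6,7-hexahydroazulen-1(2H)-one
Product: 9 (1R,3aS,4S)-4-(tert-butyldimethylsilyloxy)-3a-methyl-1-(propan-2-yl)-1,2,3,3a,4,5,6,7-octahydroazulen-1-ol (4β-OH, 4α-isopropyl, C5=C6)
Conditions: iPrMgCl, CeCl3 (anhydrous), THF, −78 to −40 °C
Reagents that add atoms: isopropylmagnesium chloride, CC(C)[Mg]Cl
Why: 1,2-addition of the organocerium reagent (which suppresses enolisation, β-hydride reduction and conjugate addition) should occur on the α face of the cyclopentanone, anti to the pseudoaxial C1 methyl lying 1,3 to the carbonyl carbon, which sets C4 with hydroxyl β (cis to CH3) and isopropyl α.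

**Step 8**
Reactants: 9 (1R,3aS,4S)-4-(tert-butyldimethylsilyloxy)-3a-methyl-1-(propan-2-yl)-1,2,3,3a,4,5,6,7-octahydroazulen-1-ol
Product: 11 10β-(tert-butyldimethylsilyloxy)-4α-isopropyl-1β-methyl-5α-H-perhydroazulene-4β,6α-diol (trans-fused), via C6 alkylborane 10 (not isolated)
Conditions: BH3·THF (4 equiv), THF, 0 °C to rt; then NaOH (3 M aq.), H2O2 (30 %), 0 °C to rt
Reagents that add atoms: borane, B (boron stays only in intermediate 10); hydrogen peroxide, OO
Why: hydroboration–oxidation, in which syn addition of B–H with boron on the less substituted C6 is expected from the α face, anti to the C1 methyl that is 1,3-syn-axial to C6 (the bias that gives 5α-H,6α-ols from Δ5-steroids) and anti to the allylic C4 oxygen, so that one step sets C5 (H trans to CH3, trans ring fusion) and C6 (α-OH, formed with retention on oxidation).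

**Step 9**
Reactants: 12 4-hydroxybenzoic acid
Product: 14 4-(triisopropylsilyloxy)benzoic acid, via bis(triisopropylsilyl) derivative 13 (not isolated)
Conditions: TIPSCl (2.2 equiv), imidazole, DMF, rt; then K2CO3, MeOH/THF/H2O, 0 °C; acidify to pH 4
Reagents that add atoms: triisopropylsilyl chloride, CC(C)[Si](Cl)(C(C)C)C(C)C
Why: silylation of both acidic OH groups followed by selective hydrolysis of the far more labile silyl ester (acyloxy leaving group on silicon) leaves the aryl silyl ether.

**Step 10**
Reactants: 11 10β-(tert-butyldimethylsilyloxy)-4α-isopropyl-1β-methyl-5α-H-perhydroazulene-4β,6α-diol, 14 4-(triisopropylsilyloxy)benzoic acid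
Product: 15 10β-(tert-butyldimethylsilyloxy)-4β-hydroxy-4α-isopropyl-1β-methyl-5α-H-perhydroazulen-6α-yl 4-(triisopropylsilyloxy)benzoate
Conditions: DCC, DMAP (cat.), CH2Cl2, rt
Reagents that add atoms: none
Why: Steglich esterification in which only the secondary C6 alcohol is acylated, the tertiary C4 carbinol being inert as is usual for such 4,6-diol arrays.

**Step 11**
Reactants: 15 10β-(tert-butyldimethylsilyloxy)-4β-hydroxy-4α-isopropyl-1β-methyl-5α-H-perhydroazulen-6α-yl 4-(triisopropylsilyloxy)benzoate
Product: 16 4β,10β-dihydroxy-4α-isopropyl-1β-methyl-5α-H-perhydroazulen-6α-yl 4-(triisopropylsilyloxy)benzoate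
Conditions: HF (48 % aq.), MeCN, 0 °C to rt
Reagents that add atoms: none
Why: under acidic fluoride conditions alkyl silyl ethers are cleaved faster than aryl silyl ethers (the reverse of basic fluoride), and the bulkier triisopropylsilyl group on the electron-poor phenol adds margin, so only the C10 ether should be removed.

**Step 12**
Reactants: 16 4β,10β-dihydroxy-4α-isopropyl-1β-methyl-5α-H-perhydroazulen-6α-yl 4-(triisopropylsilyloxy)benzoate
Product: 18 4β-hydroxy-4α-isopropyl-1β-methyl-10-oxo-5α-H-perhydroazul-8-en-6α-yl 4-(triisopropylsilyloxy)benzoate (C10 ketone conjugated with C8=C9), via C10 ketone 17 (not isolated)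
Conditions: IBX (3 equiv), DMSO/PhMe, 70 °C
Reagents that add atoms: none
Why: IBX oxidises the secondary alcohol to the ketone and at 70 °C dehydrogenates it through its enol (IBX dehydrogenation of ketones); enolisation is possible only toward C9 because C1 is quaternary, so the C8=C9 enone is the only regioisomer.

**Step 13**
Reactants: 18 4β-hydroxy-4α-isopropyl-1β-methyl-10-oxo-5α-H-perhydroazul-8-en-6α-yl 4-(triisopropylsilyloxy)benzoate
Product: 20 4β-hydroxy-4α-isopropyl-1β,8-dimethyl-10-oxo-5α-H-perhydroazul-8-en-6α-yl 4-(triisopropylsilyloxy)benzoate, via lithium enolate 19 (not isolated)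
Conditions: Me2CuLi (from MeLi, CuI; 3 equiv), THF, −78 °C; then PhS(Cl)=N-t-Bu, −78 °C
Reagents that add atoms: lithium dimethylcuprate (prepared from MeLi and CuI), [Li+].C[Cu-]C
Why: conjugate addition of the Gilman reagent at C8 followed, in the same flask, by Mukaiyama dehydrogenation of the enolate with N-tert-butylbenzenesulfinimidoyl chloride (α-sulfenylation, then syn elimination through a five-membered transition state) returns the enone now carrying the C8 methyl; the transient C8 stereocentre is erased and the weakly basic cuprate at −78 °C should not cause γ-deprotonation.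

**Step 14**
Reactants: 20 4β-hydroxy-4α-isopropyl-1β,8-dimethyl-10-oxo-5α-H-perhydroazul-8-en-6α-yl 4-(triisopropylsilyloxy)benzoate
Product: 21 4β,10β-dihydroxy-4α-isopropyl-1β,8-dimethyl-5α-H-perhydroazul-8-en-6α-yl 4-(triisopropylsilyloxy)benzoate
Conditions: NaBH4, CeCl3·7H2O, MeOH, −78 °C
Reagents that add atoms: none
Why: Luche 1,2-reduction in which hydride should add to C10 from the α face, anti to the axial methyl on the adjacent quaternary C1 (as in reductions of ketones flanked by an angular methyl group), giving the 10β-allylic alcohol with OH cis to CH3 and no conjugate reduction.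

**Step 15**
Reactants: 21 4β,10β-dihydroxy-4α-isopropyl-1β,8-dimethyl-5α-H-perhydroazul-8-en-6α-yl 4-(triisopropylsilyloxy)benzoate, 22 angelic acid ((Z)-2-methylbut-2-enoic acid)
Product: 24 4β-hydroxy-4α-isopropyl-1β,8-dimethyl-10β-[(Z)-2-methylbut-2-enoyloxy]-5α-H-perhydroazul-8-en-6α-yl 4-(triisopropylsilyloxy)benzoate, via mixed anhydride 23 (not isolated)
Conditions: 22, 2,4,6-Cl3C6H2COCl, Et3N, PhMe, rt; then 21, 80 °C
Reagents that add atoms: 2,4,6-trichlorobenzoyl chloride, O=C(Cl)c1c(Cl)cc(Cl)cc1Cl (its atoms stay only in intermediate 23)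
Why: Yamaguchi-type acylation through the mixed anhydride without a nucleophilic pyridine catalyst, conditions under which hindered secondary alcohols are angeloylated with retention of the Z geometry; the alcohol attacks the less shielded angeloyl carbonyl and the tertiary C4 hydroxyl stays free.

**Step 16**
Reactants: 24 4β-hydroxy-4α-isopropyl-1β,8-dimethyl-10β-[(Z)-2-methylbut-2-enoyloxy]-5α-H-perhydroazul-8-en-6α-yl 4-(triisopropylsilyloxy)benzoate
Product: 25 (3R,3aS,4S,8S,8aS)-3-hydroxy-6,8a-dimethyl-8-{[(2Z)-2-methylbut-2-enoyl]oxy}-3-(propan-2-yl)-1,2,3,3a,4,5,8,8a-octahydroazulen-4-yl 4-hydroxybenzoate (CNP0273650.10)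
Conditions: Bu4NF, AcOH, THF, 0 °C
Reagents that add atoms: none
Why: fluoride cleaves the aryl silyl ether rapidly at 0 °C, and AcOH buffering keeps phenoxide and fluoride from attacking the two esters or isomerising the angelate.

**Compound list**
1 | cycloheptane-1,3-dione | O=C1CCCCC(=O)C1 | starting material
2 | 2-methylcycloheptane-1,3-dione | CC1C(=O)CCCCC1=O | intermediate
3 | 3-iodo-2-methylcyclohept-2-en-1-one | CC1=C(I)CCCCC1=O | intermediate
4 | (S)-3-iodo-2-methylcyclohept-2-en-1-ol | O[C@H]1CCCCC(I)=C1C | intermediate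
5 | (S)-tert-butyl[(3-iodo-2-methylcyclohept-2-en-1-yl)oxy]dimethylsilane | CC(C)(C)[Si](C)(C)O[C@H]1CCCCC(I)=C1C | intermediate
6 | tributyl(vinyl)stannane | C=C[Sn](CCCC)(CCCC)CCCC | starting material
7 | (S)-1-[3-(tert-butyldimethylsilyloxy)-2-methylcyclohept-1-en-1-yl]prop-2-en-1-one | CC(C)(C)[Si](C)(C)O[C@H]1CCCCC(C(=O)C=C)=C1C | intermediate
8 | (3aS,4S)-4-(tert-butyldimethylsilyloxy)-3a-methyl-3,3a,4,5,6,7-hexahydroazulen-1(2H)-one | CC(C)(C)[Si](C)(C)O[C@H]1CCCC=C2[C@]1(C)CCC2=O | intermediate
9 | (1R,3aS,4S)-4-(tert-butyldimethylsilyloxy)-3a-methyl-1-(propan-2-yl)-1,2,3,3a,4,5,6,7-octahydroazulen-1-ol | CC(C)(C)[Si](C)(C)O[C@H]1CCCC=C2[C@]1(C)CC[C@@]2(O)C(C)C | intermediate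
10 | 6α-boryl-10β-(tert-butyldimethylsilyloxy)-4α-isopropyl-1β-methyl-5α-H-perhydroazulen-4β-ol (C6 alkylborane, written as the monoalkylborane) | CC(C)(C)[Si](C)(C)O[C@H]1CCC[C@H](B)[C@@H]2[C@]1(C)CC[C@@]2(O)C(C)C | intermediate (not isolated)
11 | 10β-(tert-butyldimethylsilyloxy)-4α-isopropyl-1β-methyl-5α-H-perhydroazulene-4β,6α-diol | CC(C)(C)[Si](C)(C)O[C@H]1CCC[C@H](O)[C@@H]2[C@]1(C)CC[C@@]2(O)C(C)C | intermediate
12 | 4-hydroxybenzoic acid | OC(=O)c1ccc(O)cc1 | starting material
13 | triisopropylsilyl 4-(triisopropylsilyloxy)benzoate | CC(C)[Si](C(C)C)(C(C)C)OC(=O)c1ccc(O[Si](C(C)C)(C(C)C)C(C)C)cc1 | intermediate (not isolated)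
14 | 4-(triisopropylsilyloxy)benzoic acid | CC(C)[Si](Oc1ccc(C(=O)O)cc1)(C(C)C)C(C)C | intermediate
15 | 10β-(tert-butyldimethylsilyloxy)-4β-hydroxy-4α-isopropyl-1β-methyl-5α-H-perhydroazulen-6α-yl 4-(triisopropylsilyloxy)benzoate | CC(C)(C)[Si](C)(C)O[C@H]1CCC[C@H](OC(=O)c3ccc(O[Si](C(C)C)(C(C)C)C(C)C)cc3)[C@@H]2[C@]1(C)CC[C@@]2(O)C(C)C | intermediate
16 | 4β,10β-dihydroxy-4α-isopropyl-1β-methyl-5α-H-perhydroazulen-6α-yl 4-(triisopropylsilyloxy)benzoate | O[C@H]1CCC[C@H](OC(=O)c3ccc(O[Si](C(C)C)(C(C)C)C(C)C)cc3)[C@@H]2[C@]1(C)CC[C@@]2(O)C(C)C | intermediate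
17 | 4β-hydroxy-4α-isopropyl-1β-methyl-10-oxo-5α-H-perhydroazulen-6α-yl 4-(triisopropylsilyloxy)benzoate | O=C1CCC[C@H](OC(=O)c3ccc(O[Si](C(C)C)(C(C)C)C(C)C)cc3)[C@@H]2[C@]1(C)CC[C@@]2(O)C(C)C | intermediate (not isolated)
18 | 4β-hydroxy-4α-isopropyl-1β-methyl-10-oxo-5α-H-perhydroazul-8-en-6α-yl 4-(triisopropylsilyloxy)benzoate | O=C1C=CC[C@H](OC(=O)c3ccc(O[Si](C(C)C)(C(C)C)C(C)C)cc3)[C@@H]2[C@]1(C)CC[C@@]2(O)C(C)C | intermediate
19 | lithium C9=C10 enolate of the 8-methyl-10-ketone, C4 oxygen as lithium alkoxide, C8 configuration not defined | [Li]OC1=CC(C)C[C@H](OC(=O)c3ccc(O[Si](C(C)C)(C(C)C)C(C)C)cc3)[C@@H]2[C@]1(C)CC[C@@]2(O[Li])C(C)C | intermediate (not isolated)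
20 | 4β-hydroxy-4α-isopropyl-1β,8-dimethyl-10-oxo-5α-H-perhydroazul-8-en-6α-yl 4-(triisopropylsilyloxy)benzoate | O=C1C=C(C)C[C@H](OC(=O)c3ccc(O[Si](C(C)C)(C(C)C)C(C)C)cc3)[C@@H]2[C@]1(C)CC[C@@]2(O)C(C)C | intermediate
21 | 4β,10β-dihydroxy-4α-isopropyl-1β,8-dimethyl-5α-H-perhydroazul-8-en-6α-yl 4-(triisopropylsilyloxy)benzoate | O[C@H]1C=C(C)C[C@H](OC(=O)c3ccc(O[Si](C(C)C)(C(C)C)C(C)C)cc3)[C@@H]2[C@]1(C)CC[C@@]2(O)C(C)C | intermediate
22 | angelic acid, (Z)-2-methylbut-2-enoic acid | C/C=C(/C)C(=O)O | starting material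
23 | (Z)-2-methylbut-2-enoic 2,4,6-trichlorobenzoic anhydride | C/C=C(/C)C(=O)OC(=O)c1c(Cl)cc(Cl)cc1Cl | intermediate (not isolated)
24 | 4β-hydroxy-4α-isopropyl-1β,8-dimethyl-10β-[(Z)-2-methylbut-2-enoyloxy]-5α-H-perhydroazul-8-en-6α-yl 4-(triisopropylsilyloxy)benzoate | C/C=C(/C)C(=O)O[C@H]1C=C(C)C[C@H](OC(=O)c2ccc(O[Si](C(C)C)(C(C)C)C(C)C)cc2)[C@@H]2[C@]1(C)CC[C@@]2(O)C(C)C | intermediate
25 | (3R,3aS,4S,8S,8aS)-3-hydroxy-6,8a-dimethyl-8-{[(2Z)-2-methylbut-2-enoyl]oxy}-3-(propan-2-yl)-1,2,3,3a,4,5,8,8a-octahydroazulen-4-yl 4-hydroxybenzoate | C/C=C(/C)C(=O)O[C@H]1C=C(C)C[C@H](OC(=O)c2ccc(O)cc2)[C@@H]2[C@]1(C)CC[C@@]2(O)C(C)C | target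

Total step count: 16 (15 on the main line plus step 9 for the aryl acid). Longest linear sequence: 15 steps (steps 1–8 and 10–16).

**Steps most likely to fail**

Step 6. The oxyallyl cation may lose a proton unselectively (C2 instead of C6), a group may shift from quaternary C1, the vinyl ketone may polymerise, or the silyl ether may be lost to the Lewis acid. The fallback sets out from 5 and uses a silicon-directed Nazarov cyclisation, which fixes the termination and shortens the cation lifetime. Carbonylative Stille coupling of 5 with (E)-tributyl[2-(trimethylsilyl)vinyl]stannane (Pd(PPh3)4, CO) would give the β-silyl dienone F1. FeCl3 in CH2Cl2 at −50 °C should cyclise it with loss of the silyl group to the C2=C3 cyclopentenone F2, whose C5 configuration is immaterial. Hydrogenation (H2, Pd/C, EtOAc) gives the saturated ketone F3. The more substituted trimethylsilyl enol ether F4 is formed under equilibrating conditions (TMSCl, NaI, Et3N, MeCN). Saegusa–Ito dehydrogenation (Pd(OAc)2, MeCN) can eliminate only toward C6 and comes back to the route at 8.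

Step 8. Borane may approach the hindered C5=C6 alkene from the β face (past OH and CH3 instead of isopropyl and the ring), or with poor facial selectivity, giving the cis-fused 6β-alcohol. The fallback sets out from 9 and replaces kinetic face selection by thermodynamic control at C5 and hydroxyl-directed hydride delivery at C6. The hydroboration product, taken as the 5β-H,6β-diol F5, is oxidised with Dess–Martin periodinane to the cis-fused β-hydroxy ketone F6. Brief equilibration at C5 (DBU cat., CH2Cl2, 0 °C, kept short to avoid dehydration or retro-aldol cleavage) should give the trans-fused β-hydroxy ketone F7, which places C6 trans to the C4 isopropyl group. Evans–Saksena reduction (Me4NBH(OAc)3, MeCN/AcOH, −25 °C) then delivers hydride from the C4-bound borate to give the 1,3-anti diol and comes back to the route at 11.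

Step 15. Acylation of the neopentylic allylic alcohol may be slow enough for the activated angeloyl donor to isomerise from Z to E, giving tiglate. The fallback sets out from 21 and builds the Z alkene on the substrate instead of transferring it. Steglich esterification of 21 with 2-[bis(2,2,2-trifluoroethoxy)phosphoryl]propanoic acid (DCC, DMAP) gives the phosphonate ester F8. Still–Gennari olefination (KN(SiMe3)2, 18-crown-6, THF, −78 °C, then acetaldehyde) should form the (Z)-2-methylbut-2-enoate and comes back to the route at 24.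

**Further compounds**
F1 | step 6 | (S,E)-1-[3-(tert-butyldimethylsilyloxy)-2-methylcyclohept-1-en-1-yl]-3-(trimethylsilyl)prop-2-en-1-one | CC(C)(C)[Si](C)(C)O[C@H]1CCCCC(C(=O)/C=C/[Si](C)(C)C)=C1C
F2 | step 6 | 10β-(tert-butyldimethylsilyloxy)-1β-methyl-5β-H-hydroazul-2-en-4-one (cis-fused cyclopentenone) | CC(C)(C)[Si](C)(C)O[C@H]1CCCC[C@H]2[C@]1(C)C=CC2=O
F3 | step 6 | 10β-(tert-butyldimethylsilyloxy)-1β-methyl-5β-H-perhydroazulen-4-one | CC(C)(C)[Si](C)(C)O[C@H]1CCCC[C@H]2[C@]1(C)CCC2=O
F4 | step 6 | 10β-(tert-butyldimethylsilyloxy)-1β-methyl-4-(trimethylsilyloxy)hydroazul-4(5)-ene (C4=C5 silyl enol ether) | CC(C)(C)[Si](C)(C)O[C@H]1CCCCC2=C(O[Si](C)(C)C)CC[C@]12C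
F5 | step 8 | 10β-(tert-butyldimethylsilyloxy)-4α-isopropyl-1β-methyl-5β-H-perhydroazulene-4β,6β-diol | CC(C)(C)[Si](C)(C)O[C@H]1CCC[C@@H](O)[C@H]2[C@]1(C)CC[C@@]2(O)C(C)C
F6 | step 8 | 10β-(tert-butyldimethylsilyloxy)-4β-hydroxy-4α-isopropyl-1β-methyl-5β-H-perhydroazulen-6-one | CC(C)(C)[Si](C)(C)O[C@H]1CCCC(=O)[C@H]2[C@]1(C)CC[C@@]2(O)C(C)C
F7 | step 8 | 10β-(tert-butyldimethylsilyloxy)-4β-hydroxy-4α-isopropyl-1β-methyl-5α-H-perhydroazulen-6-one | CC(C)(C)[Si](C)(C)O[C@H]1CCCC(=O)[C@@H]2[C@]1(C)CC[C@@]2(O)C(C)C
F8 | step 15 | 10β-{2-[bis(2,2,2-trifluoroethoxy)phosphoryl]propanoyloxy}-4β-hydroxy-4α-isopropyl-1β,8-dimethyl-5α-H-perhydroazul-8-en-6α-yl 4-(triisopropylsilyloxy)benzoate (either configuration at the phosphonate-bearing carbon) | CC(C(=O)O[C@H]1C=C(C)C[C@H](OC(=O)c2ccc(O[Si](C(C)C)(C(C)C)C(C)C)cc2)[C@@H]2[C@]1(C)CC[C@@]2(O)C(C)C)P(=O)(OCC(F)(F)F)OCC(F)(F)F
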